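**Retrosynthetic overview**
- The target comes from its tris-benzyl ether by one global hydrogenolysis.
- The benzofuran comes from a 3-(homoallyloxy)pyridazine. One thermal intramolecular Diels–Alder / N2 loss / dehydrogenation builds the benzene ring (pyridazine C3–C6 plus the vinyl group) and the dihydrofuran ring (the O–C–C tether) together. The 7-OMe and the C5 chain arrive on the pyridazine.
- The pyridazinyl ether comes from an anti homoallylic alcohol and 3-chloro-4-methoxy-6-alkylpyridazine by SNAr. The chloropyridazine comes from 3,6-dichloro-4-methoxypyridazine by site-selective B-alkyl Suzuki coupling.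
- Both stereocentres come from one Ir-catalysed anti-(hydroxymethyl)allylation of O-benzylsyringaldehyde and are not touched again.
- Ring order: the syringyl ring is bought; the pyridazine ring is bought and sacrificed; the benzofuran benzene ring and the dihydrofuran ring are formed last, in the same step.

Assumption: (S)-SEGPHOS is written as the ligand hand that gives the (1S,2R)-diol. If a Mosher check on the first run shows the antipode, (R)-SEGPHOS is used and nothing else changes.

**Step 1**
Reactants: 1 4-(benzyloxy)-3,5-dimethoxybenzaldehyde; 2 4-vinyl-1,3-dioxolan-2-one (racemic)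
Product: 3 (1S,2R)-1-[4-(benzyloxy)-3,5-dimethoxyphenyl]-2-vinylpropane-1,3-diol
Conditions: [Ir(cod)Cl]2 (2.5 mol%), (S)-SEGPHOS (5 mol%), 4-cyano-3-nitrobenzoic acid (10 mol%), K3PO4 (10 mol%), i-PrOH (2 equiv), THF, 90 °C
Reagents that add atoms: none
Why: Krische-type transfer-hydrogenative carbonyl (hydroxymethyl)allylation, in which the allylic carbonate ionises and loses CO2 to an (E)-σ-(4-hydroxybut-2-enyl)iridium that adds through a closed chair transition state (anti, setting C1/C2 relative configuration) while the cyclometallated Ir–SEGPHOS complex selects the aldehyde face (absolute configuration 1S,2R).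

**Step 2**
Reactants: 3 (1S,2R)-1-[4-(benzyloxy)-3,5-dimethoxyphenyl]-2-vinylpropane-1,3-diol
Product: 4 (1S,2R)-1-[4-(benzyloxy)-3,5-dimethoxyphenyl]-2-[(benzyloxy)methyl]but-3-en-1-ol
Conditions: BnBr (1.1 equiv), Ag2O (1.5 equiv), CH2Cl2, rt
Reagents that add atoms: benzyl bromide, BrCc1ccccc1
Why: Ag2O-mediated mono-O-benzylation (Williamson type) goes to the unhindered primary hydroxyl and leaves the hindered benzylic secondary one free; a benzyl ether is chosen because, unlike a silyl or acyl group, it cannot migrate to the neighbouring alkoxide in step 4.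

**Step 3**
Reactants: 5 allyl benzyl ether; 6 3,6-dichloro-4-methoxypyridazine
Product: 8 6-[3-(benzyloxy)propyl]-3-chloro-4-methoxypyridazine, via B-[3-(benzyloxy)propyl]-9-BBN 7 (not isolated)
Conditions: 9-BBN-H (1.05 equiv), THF, 0 °C to rt; then 6 (1.0 equiv), Pd(dppf)Cl2 (5 mol%), aq. K3PO4 (3 equiv), THF/DMF, 60 °C
Reagents that add atoms: none
Why: anti-Markovnikov hydroboration then B-alkyl Suzuki–Miyaura coupling, with oxidative addition expected at C6–Cl (meta to the OMe donor, unhindered) rather than at C3–Cl (flanked by and conjugated with the OMe group).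

**Step 4**
Reactants: 4 (1S,2R)-1-[4-(benzyloxy)-3,5-dimethoxyphenyl]-2-[(benzyloxy)methyl]but-3-en-1-ol; 8 6-[3-(benzyloxy)propyl]-3-chloro-4-methoxypyridazine
Product: 9 6-[3-(benzyloxy)propyl]-3-{[(1S,2R)-1-[4-(benzyloxy)-3,5-dimethoxyphenyl]-2-[(benzyloxy)methyl]but-3-en-1-yl]oxy}-4-methoxypyridazine
Conditions: NaH (1.2 equiv), THF/DMF, 0 °C; then 8, 0 to 60 °C
Reagents that add atoms: none
Why: SNAr (addition–elimination) of the sodium alkoxide at the only remaining C–Cl, which is activated by the adjacent ring nitrogen; only the O–H bond of 4 reacts, so both stereocentres are retained.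

**Step 5**
Reactants: 9 6-[3-(benzyloxy)propyl]-3-{[(1S,2R)-1-[4-(benzyloxy)-3,5-dimethoxyphenyl]-2-[(benzyloxy)methyl]but-3-en-1-yl]oxy}-4-methoxypyridazine
Product: 12 (2S,3R)-2-[4-(benzyloxy)-3,5-dimethoxyphenyl]-3-[(benzyloxy)methyl]-5-[3-(benzyloxy)propyl]-7-methoxy-2,3-dihydro-1-benzofuran, via diazabicyclo[2.2.2]octadiene cycloadduct 10 (not isolated), via 3a,4-dihydrobenzofuran 11 (not isolated)
Conditions: 1,3,5-triisopropylbenzene (0.01 M, degassed), 230 °C, sealed tube; then DDQ (1.05 equiv), PhMe, 0 °C, 15 min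
Reagents that add atoms: none
Why: Proposed new method: the 1,2-diazine is the 4π component across C3/C6 and the tethered terminal alkene the 2π component (three-atom O–C–C tether, helped by its two substituents), so one [4+2] closes the dihydrofuran and the new six-membered carbocycle together, irreversible N2 loss gives the cyclohexadiene and DDQ aromatises it, while C2 and C3 from step 1 are spectators and the transient C3a centre is erased; the closest known reactions are the thermal intramolecular inverse-electron-demand Diels–Alder reactions of 3-(but-3-ynyloxy)pyridazines to 2,3-dihydrobenzofurans and of 3-(2-allylphenoxy)pyridazines to xanthenes, here stretched to a more electron-rich diazine and a simple alkene.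

**Step 6**
Reactants: 12 (2S,3R)-2-[4-(benzyloxy)-3,5-dimethoxyphenyl]-3-[(benzyloxy)methyl]-5-[3-(benzyloxy)propyl]-7-methoxy-2,3-dihydro-1-benzofuran
Product: 13 4-[(2S,3R)-3-(hydroxymethyl)-5-(3-hydroxypropyl)-7-methoxy-2,3-dihydro-1-benzofuran-2-yl]-2,6-dimethoxyphenol
Conditions: H2 (1 atm), Pd(OH)2/C, EtOAc/MeOH, rt
Reagents that add atoms: none
Why: catalytic hydrogenolysis removes the aryl and the two primary alkyl benzyl ethers in one step, and is stopped at full conversion (neutral medium, 1 atm) so that the ring C2–O bond and both stereocentres stay intact.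

**Compound list**
1 | 4-(benzyloxy)-3,5-dimethoxybenzaldehyde (O-benzylsyringaldehyde) | COc1cc(C=O)cc(OC)c1OCc1ccccc1 | starting material
2 | 4-vinyl-1,3-dioxolan-2-one (vinyl ethylene carbonate, racemic) | C=CC1COC(=O)O1 | starting material
3 | (1S,2R)-1-[4-(benzyloxy)-3,5-dimethoxyphenyl]-2-vinylpropane-1,3-diol | COc1cc(cc(OC)c1OCc1ccccc1)[C@@H](O)[C@@H](CO)C=C | intermediate
4 | (1S,2R)-1-[4-(benzyloxy)-3,5-dimethoxyphenyl]-2-[(benzyloxy)methyl]but-3-en-1-ol | COc1cc(cc(OC)c1OCc1ccccc1)[C@@H](O)[C@@H](COCc1ccccc1)C=C | intermediate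
5 | allyl benzyl ether | C=CCOCc1ccccc1 | starting material
6 | 3,6-dichloro-4-methoxypyridazine | COc1cc(Cl)nnc1Cl | starting material
7 | 9-[3-(benzyloxy)propyl]-9-borabicyclo[3.3.1]nonane | C(CCOCc1ccccc1)B1C2CCCC1CCC2 | intermediate (not isolated)
8 | 6-[3-(benzyloxy)propyl]-3-chloro-4-methoxypyridazine | COc1cc(CCCOCc2ccccc2)nnc1Cl | intermediate
9 | 6-[3-(benzyloxy)propyl]-3-{[(1S,2R)-1-[4-(benzyloxy)-3,5-dimethoxyphenyl]-2-[(benzyloxy)methyl]but-3-en-1-yl]oxy}-4-methoxypyridazine | COc1cc(cc(OC)c1OCc1ccccc1)[C@@H](Oc1nnc(CCCOCc2ccccc2)cc1OC)[C@@H](COCc1ccccc1)C=C | intermediate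
10 | Diels–Alder adduct: tetrahydrofuran-fused 2,3-diazabicyclo[2.2.2]octa-2,5-diene with the N=N bridge across future C5/C7a (C2 and C3 as in 9; C3a and bridgeheads unspecified) | COc1cc([C@H]2OC34N=NC(CCCOCc5ccccc5)(C=C3OC)CC4[C@@H]2COCc2ccccc2)cc(OC)c1OCc1ccccc1 | intermediate (not isolated)
11 | (2S,3R)-2-[4-(benzyloxy)-3,5-dimethoxyphenyl]-3-[(benzyloxy)methyl]-5-[3-(benzyloxy)propyl]-7-methoxy-2,3,3a,4-tetrahydro-1-benzofuran (C3a epimers) | COc1cc([C@H]2OC3=C(OC)C=C(CCCOCc4ccccc4)CC3[C@@H]2COCc2ccccc2)cc(OC)c1OCc1ccccc1 | intermediate (not isolated)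
12 | (2S,3R)-2-[4-(benzyloxy)-3,5-dimethoxyphenyl]-3-[(benzyloxy)methyl]-5-[3-(benzyloxy)propyl]-7-methoxy-2,3-dihydro-1-benzofuran | COc1cc([C@H]2Oc3c(OC)cc(CCCOCc4ccccc4)cc3[C@@H]2COCc2ccccc2)cc(OC)c1OCc1ccccc1 | intermediate
13 | 4-[(2S,3R)-3-(hydroxymethyl)-5-(3-hydroxypropyl)-7-methoxy-2,3-dihydro-1-benzofuran-2-yl]-2,6-dimethoxyphenol | COc1cc([C@H]2Oc3c(OC)cc(CCCO)cc3[C@@H]2CO)cc(OC)c1O | target

**Step count**
Total: 6 steps. Longest linear sequence: 5 steps (1, 2, 4, 5, 6); step 3 is a one-step side branch.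

**Steps most likely to fail**

The most likely to fail is step 5. The diazine carries two alkoxy groups and an alkyl group, and the alkene is unactivated. At 230 °C a retro-ene loss of the pyridazinone from the benzylic ether can compete with cycloaddition, and DDQ can over-oxidise 12 to the benzofuran. The fallback sets out from 9 and replaces the alkene by a far more reactive, self-aromatising dienophile. Hydroboration–oxidation of the vinyl group (9-BBN; NaBO3) gives (3R,4S)-4-[4-(benzyloxy)-3,5-dimethoxyphenyl]-3-[(benzyloxy)methyl]-4-({6-[3-(benzyloxy)propyl]-4-methoxypyridazin-3-yl}oxy)butan-1-ol F1. Dess–Martin oxidation gives the corresponding butanal F2. With pyrrolidine and 4 Å sieves in dioxane at 60–100 °C this forms the (E)-pyrrolidine enamine F3. The enamine undergoes the same intramolecular inverse-demand Diels–Alder reaction well below the elimination temperature to give the pyrrolidinyl diazabicyclooctadiene cycloadduct F4. This loses N2 to the 4-(pyrrolidin-1-yl)-3a,4-dihydrobenzofuran F5, which loses pyrrolidine and so reaches 12 without an oxidant. The fallback comes back to the route at 12.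

The second is step 3. The site selectivity between the two C–Cl bonds of 6 is argued, not known, and bis-coupling is possible. The fallback sets out from borane 7 and uses a pyridazine with only one halide. Coupling 7 with 6-chloro-4-methoxypyridazin-3-amine (purchased) F6 under the same Pd(dppf)Cl2 conditions gives 6-[3-(benzyloxy)propyl]-4-methoxypyridazin-3-amine F7. One-pot diazotisation–chlorination of the amino group (t-BuONO, CuCl2, MeCN, 60 °C) then gives 8, where it comes back to the route.

The third is step 4. The chloride of 8 is flanked by the methoxy group and deactivated by two donors, and the nucleophile is a hindered secondary benzylic alkoxide. Heating may be needed, and heating invites side reactions. The fallback sets out from 8 and changes the leaving group. NaSMe in DMF gives 6-[3-(benzyloxy)propyl]-4-methoxy-3-(methylsulfanyl)pyridazine F8. Oxone in MeOH/H2O gives 6-[3-(benzyloxy)propyl]-3-(methanesulfonyl)-4-methoxypyridazine F9. The sulfone is displaced by the sodium alkoxide of 4 (NaHMDS, THF, −40 to 0 °C) to give 9, where it comes back to the route.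

**Further compounds**
F1 | step 5 | (3R,4S)-4-[4-(benzyloxy)-3,5-dimethoxyphenyl]-3-[(benzyloxy)methyl]-4-({6-[3-(benzyloxy)propyl]-4-methoxypyridazin-3-yl}oxy)butan-1-ol | COc1cc(cc(OC)c1OCc1ccccc1)[C@@H](Oc1nnc(CCCOCc2ccccc2)cc1OC)[C@@H](COCc1ccccc1)CCO
F2 | step 5 | (3R,4S)-4-[4-(benzyloxy)-3,5-dimethoxyphenyl]-3-[(benzyloxy)methyl]-4-({6-[3-(benzyloxy)propyl]-4-methoxypyridazin-3-yl}oxy)butanal | COc1cc(cc(OC)c1OCc1ccccc1)[C@@H](Oc1nnc(CCCOCc2ccccc2)cc1OC)[C@@H](COCc1ccccc1)CC=O
F3 | step 5 | (E)-pyrrolidine enamine of F2 | COc1cc(cc(OC)c1OCc1ccccc1)[C@@H](Oc1nnc(CCCOCc2ccccc2)cc1OC)[C@@H](COCc1ccccc1)/C=C/N1CCCC1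
F4 | step 5 | pyrrolidinyl-substituted diazabicyclo[2.2.2]octadiene cycloadduct (C2 and C3 as in 9; other centres unspecified) | COc1cc([C@H]2OC34N=NC(CCCOCc5ccccc5)(C=C3OC)C(N3CCCC3)C4[C@@H]2COCc2ccccc2)cc(OC)c1OCc1ccccc1
F5 | step 5 | (2S,3R)-2-[4-(benzyloxy)-3,5-dimethoxyphenyl]-3-[(benzyloxy)methyl]-5-[3-(benzyloxy)propyl]-7-methoxy-4-(pyrrolidin-1-yl)-2,3,3a,4-tetrahydro-1-benzofuran | COc1cc([C@H]2OC3=C(OC)C=C(CCCOCc4ccccc4)C(N4CCCC4)C3[C@@H]2COCc2ccccc2)cc(OC)c1OCc1ccccc1
F6 | step 3 | 6-chloro-4-methoxypyridazin-3-amine (purchased) | COc1cc(Cl)nnc1N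
F7 | step 3 | 6-[3-(benzyloxy)propyl]-4-methoxypyridazin-3-amine | COc1cc(CCCOCc2ccccc2)nnc1N
F8 | step 4 | 6-[3-(benzyloxy)propyl]-4-methoxy-3-(methylsulfanyl)pyridazine | COc1cc(CCCOCc2ccccc2)nnc1SC
F9 | step 4 | 6-[3-(benzyloxy)propyl]-3-(methanesulfonyl)-4-methoxypyridazine | COc1cc(CCCOCc2ccccc2)nnc1S(C)(=O)=O
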